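## Retrosynthetic overview
Numbering: ring A = C1–C5, C10; ring B = C5–C10. C3 carries the exocyclic methylene, C4 the benzyl group, C5 and C9 are the quaternary carbons, C8 is CHBr, and C11–C14 is the side chain.
1. C8–Br comes from an axial α-C8–OH by SN2 inversion (Appel). The C4–CH2–Ar bond comes from reductive coupling of a C4-aldehyde tosylhydrazone with an arylboronic acid.
2. The C3=CH2/C4–H unit comes from kinetic deconjugative protonation of an enal, which is made from the ring-A ketone by one-carbon Wittig homologation.
3. C8–OH comes from hydride opening of an α-epoxide. The C9 side chain comes from the ester of the [3,3] step via reduction, iodide and Cu-catalysed coupling.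
4. Ring B is formed second, by RCM of C5-allyl and C9-vinyl. The C9 quaternary centre is set by a Johnson–Claisen [3,3] rearrangement of a carvone-derived (E)-allylic alcohol.
5. Ring A is the carvone ring, present from the start. C5 of (S)-carvone becomes C10, and C5 of the target is built by double α′-alkylation.

Assumptions: (S)-(+)-carvone is the chiral starting material (its C5 becomes target C10, both S). The diastereoselectivities given in the "Why" lines are assumed from the stated conformational arguments. Compounds that only transfer H, act as oxidants or bases, or are catalysts are not numbered; their SMILES are given where they leave atoms.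

## Route

**Step 1**
Reactants: 1 (S)-carvone; 2 (Z)-1,4-diacetoxybut-2-ene
Product: 3 (5S)-5-[(E)-4-acetoxybut-2-en-2-yl]-2-methylcyclohex-2-en-1-one
Conditions: Hoveyda–Grubbs II (5 mol%), excess 2, CH2Cl2, 40 °C
Reagents that add atoms: 2, CC(=O)OC/C=C\COC(C)=O (listed as reactant)
Why: Cross-metathesis exchanges the 1,1-disubstituted isopropenyl alkene (the electron-poor enone alkene is inert) for the thermodynamically preferred (E)-trisubstituted allylic acetate, leaving the future C10 stereocentre untouched.

**Step 2**
Reactants: 3; 4 iodomethane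
Product: 5 (5S)-5-[(E)-4-acetoxybut-2-en-2-yl]-2,6-dimethylcyclohex-2-en-1-one (mainly 5,6-trans; C6 epimers are interconvertible and are re-set in step 3)
Conditions: LDA, THF, −78 °C; then MeI, −78 → 0 °C
Reagents that add atoms: 4, CI (listed as reactant)
Why: Kinetic enolate formation at C6 followed by enolate alkylation occurs anti to the C5 side chain.

**Step 3**
Reactants: 5; 6 allyl bromide
Product: 7 C6-methyl/C6-allyl quaternary ketone with Me cis and allyl trans to the C5 side chain (C6 becomes target C5)
Conditions: LDA, THF/HMPA, −78 → 0 °C; then allyl bromide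
Reagents that add atoms: 6, C=CCBr (listed as reactant)
Why: In the 6-methyl enolate, A(1,2) strain keeps the C5 side chain pseudo-axial, so the electrophile enters axially anti to it. This places allyl trans and Me cis to the side chain, the relative configuration of C5 versus C10 in the target.

**Step 4**
Reactants: 7
Product: 8 the free (E)-allylic alcohol
Conditions: K2CO3, MeOH, 0 °C → rt
Reagents that add atoms: none
Why: Acetate methanolysis (transesterification) frees the primary allylic alcohol without touching any stereocentre.

**Step 5**
Reactants: 8; 9 triethyl orthoacetate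
Product: 10 ethyl 2-[(C9 quaternary: Me, vinyl, ring C10)]acetate, with C5-allyl and the enone intact
Conditions: MeC(OEt)3 (10 equiv), EtCO2H (cat.), 140 °C, sealed tube
Reagents that add atoms: 9, CC(OCC)(OCC)OCC (listed as reactant)
Why: Johnson–Claisen [3,3] rearrangement of the (E)-allylic alcohol through a chair transition state. The alkene geometry fixes the relative arrangement, and the adjacent C10 stereocentre (via A(1,3) strain) selects the alkene face. This forms the C9–C11 bond and the C9 quaternary centre (Me β, chain α).

**Step 6**
Reactants: 10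
Product: 11 bicyclic enone with the C7=C8 cyclohexene (ring B)
Conditions: Grubbs II (10 mol%), CH2Cl2 (5 mM), 40 °C (ethylene lost)
Reagents that add atoms: none
Why: Ring-closing metathesis of the C5-allyl and C9-vinyl groups gives a trans-fused decalin, because they are trans-diequatorial on adjacent ring-A carbons C5 and C10.

**Step 7**
Reactants: 11
Product: 12 α-C7,C8-epoxide
Conditions: mCPBA, NaHCO3, CH2Cl2, 0 °C
Reagents that add atoms: mCPBA, OOC(=O)c1cccc(Cl)c1 (delivers O)
Why: Electrophilic epoxidation of the electron-rich C7=C8 alkene occurs from the α-face, because the β-face is blocked by the 1,3-diaxial C5 and C9 methyls; the enone alkene is untouched.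

**Step 8**
Reactants: 12
Product: 13 triol (C4 allylic OH as epimer mixture, C8 axial α-OH, C12 primary OH)
Conditions: LiAlH4 (excess), THF, 0 °C → reflux
Reagents that add atoms: none (hydride only)
Why: Fürst–Plattner trans-diaxial epoxide opening puts hydride at C7 from the β-face and leaves the axial α-OH at C8 (C8 configuration set). The ester and enone C=O are reduced in the same pot.

**Step 9**
Reactants: 13
Product: 14 C12 primary iodide (C4-OH and C8-OH unchanged)
Conditions: I2, PPh3, imidazole, CH2Cl2, 0 °C
Reagents that add atoms: iodine, II (delivers I)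
Why: Appel-type iodination is chemoselective for the unhindered primary alcohol over the two hindered secondary alcohols.

**Step 10**
Reactants: 14; 15 2-methylprop-1-enylmagnesium bromide
Product: 16 C9 side chain –CH2CH2CH=CMe2 installed (C4-OH, C8-OH free)
Conditions: 15 (4 equiv), Li2CuCl4 (cat.), THF, −20 °C → rt
Reagents that add atoms: 15, CC(C)=C[Mg]Br (listed as reactant)
Why: Cu-catalysed Kumada–Corriu sp3–sp2 coupling of a primary alkyl iodide builds the 4-methylpent-3-enyl terminus; excess Grignard covers the free alkoxides.

**Step 11**
Reactants: 16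
Product: 17 enone (C4=O, C3-Me/C2=C3), C8-OH retained
Conditions: activated MnO2, CH2Cl2, rt
Reagents that add atoms: none
Why: MnO2 oxidizes only the allylic C4 alcohol, restoring the enone and erasing the C4 epimer mixture.

**Step 12**
Reactants: 17; 18 (methoxymethyl)triphenylphosphonium chloride
Product: 19 dienyl methyl ether (C4=CH–OMe, C3(Me)=C2)
Conditions: Ph3P+CH2OMe Cl−, KOtBu, THF, 0 → 60 °C
Reagents that add atoms: 18, COC[P+](c1ccccc1)(c1ccccc1)c1ccccc1.[Cl-] (listed as reactant)
Why: Wittig methoxymethylenation adds the carbon that will become the benzylic CH2.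

**Step 13**
Reactants: 19
Product: 20 conjugated enal, C4(CHO)=C3(Me) with C2H2
Conditions: aq. oxalic acid, THF, rt
Reagents that add atoms: water, O (delivers the aldehyde O)
Why: Vinylogous enol-ether hydrolysis proceeds by δ-protonation at C2 and delivers the tetrasubstituted enal.

**Step 14**
Reactants: 20
Product: 21 β,γ-unsaturated aldehyde (C3=CH2 exocyclic, C4–H α, CHO equatorial β)
Conditions: KHMDS (2.2 equiv), THF, −78 °C; then AcOH, −78 °C
Reagents that add atoms: none (AcOH delivers H)
Why: γ-Deprotonation at the C3 methyl gives the extended dienolate, and kinetic α-protonation (deconjugation) from the α-face, since the β-face is shielded by the axial C5-Me, creates the exocyclic methylene and sets C4 (equatorial CHO β, matching the target).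

**Step 15**
Reactants: 21; 22 p-toluenesulfonylhydrazide
Product: 23 N-tosylhydrazone (E)
Conditions: TsNHNH2, MeOH, rt
Reagents that add atoms: 22, Cc1ccc(cc1)S(=O)(=O)NN (listed as reactant)
Why: Condensation masks the epimerizable aldehyde as a stable coupling partner, with no change at C4.

**Step 16**
Reactants: 24 methyl 3,5-dibromo-4-hydroxybenzoate; 25 TBSCl
Product: 26 methyl 3,5-dibromo-4-(TBSO)benzoate
Conditions: TBSCl, imidazole, DMF, rt
Reagents that add atoms: 25, C[Si](C)(Cl)C(C)(C)C (listed as reactant)
Why: O-silylation protects the phenol for the organometallic step.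

**Step 17**
Reactants: 26; 27 trimethyl borate
Product: 28 methyl 3-bromo-4-(TBSO)-5-boronobenzoate
Conditions: i-PrMgCl·LiCl (1.0 equiv), THF, −40 °C; then B(OMe)3; aqueous workup
Reagents that add atoms: 27, COB(OC)OC (listed as reactant)
Why: One-equivalent Br/Mg exchange on the symmetrical dibromide, then borylation, gives the mono-boronic acid with the remaining Br placed correctly (ortho to OTBS).

**Step 18**
Reactants: 23; 28
Product: 29 C4–CH2–Ar coupled compound (C8-OH, aryl-OTBS, CO2Me)
Conditions: 28 (2 equiv), K2CO3, 1,4-dioxane, 110 °C
Reagents that add atoms: 28 (aryl donor, listed as reactant)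
Why: Barluenga reductive coupling (tosylhydrazone → diazoalkane → boronic acid, 1,2-aryl shift) converts the CHO carbon into the benzylic CH2 under metal-free conditions; C4 is not touched.

**Step 19**
Reactants: 29; 30 carbon tetrabromide
Product: 31 C8 equatorial β-bromide (aryl-OTBS, CO2Me still present)
Conditions: CBr4, PPh3, CH2Cl2, 0 → 40 °C
Reagents that add atoms: 30, BrC(Br)(Br)Br (listed as reactant)
Why: Appel bromination proceeds by SN2 with inversion, converting the axial α-OH into the equatorial β-Br at C8.

**Step 20**
Reactants: 31
Product: 32 callophycoic acid H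
Conditions: LiOH, THF/MeOH/H2O, 50 °C; pH 4 workup
Reagents that add atoms: water, O (delivers the acid and phenol O–H)
Why: Saponification of the methyl ester and base cleavage of the electron-poor aryl silyl ether give the free hydroxy acid; the C8 bromide sits equatorial with no antiperiplanar axial H, so it is not eliminated.

## Compound list
1 | (S)-carvone | CC1=CC[C@@H](CC1=O)C(C)=C | starting material
2 | (Z)-1,4-diacetoxybut-2-ene | CC(=O)OC/C=C\COC(C)=O | starting material
3 | (E)-allylic acetate from carvone cross-metathesis | CC1=CC[C@@H](CC1=O)/C(C)=C/COC(C)=O | intermediate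
4 | iodomethane | CI | starting material
5 | 6-methyl ketone (C6 epimers unspecified) | CC1=CC[C@@H](C(C)C1=O)/C(C)=C/COC(C)=O | intermediate
6 | allyl bromide | C=CCBr | starting material
7 | C6-Me/allyl quaternary ketone | CC1=CC[C@@H]([C@@](C)(CC=C)C1=O)/C(C)=C/COC(C)=O | intermediate
8 | (E)-allylic alcohol | CC1=CC[C@@H]([C@@](C)(CC=C)C1=O)/C(C)=C/CO | intermediate
9 | triethyl orthoacetate | CC(OCC)(OCC)OCC | starting material
10 | Johnson–Claisen ester (C9 quaternary) | CC1=CC[C@@H]([C@@](C)(CC=C)C1=O)[C@@](C)(CC(=O)OCC)C=C | intermediate
11 | RCM bicyclic enone | CC1=CC[C@@H]2[C@@](C)(CC(=O)OCC)C=CC[C@@]2(C)C1=O | intermediate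
12 | α-epoxide | CC1=CC[C@@H]2[C@@](C)(CC(=O)OCC)[C@H]3O[C@H]3C[C@@]2(C)C1=O | intermediate
13 | triol (C8 axial α-OH) | CC1=CC[C@@H]2[C@@](C)(CCO)[C@@H](O)CC[C@@]2(C)C1O | intermediate
14 | primary iodide | CC1=CC[C@@H]2[C@@](C)(CCI)[C@@H](O)CC[C@@]2(C)C1O | intermediate
15 | 2-methylprop-1-enylmagnesium bromide | CC(C)=C[Mg]Br | starting material
16 | side-chain alkene, diol | CC1=CC[C@@H]2[C@@](C)(CCC=C(C)C)[C@@H](O)CC[C@@]2(C)C1O | intermediate
17 | enone alcohol | O=C1C(C)=CC[C@@H]2[C@@](C)(CCC=C(C)C)[C@@H](O)CC[C@@]12C | intermediate
18 | (methoxymethyl)triphenylphosphonium chloride | COC[P+](c1ccccc1)(c1ccccc1)c1ccccc1.[Cl-] | starting material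
19 | dienyl methyl ether | COC=C1C(C)=CC[C@@H]2[C@@](C)(CCC=C(C)C)[C@@H](O)CC[C@@]12C | intermediate
20 | conjugated enal | O=CC1=C(C)CC[C@@H]2[C@@](C)(CCC=C(C)C)[C@@H](O)CC[C@@]12C | intermediate
21 | exocyclic-methylene aldehyde | C=C1CC[C@@H]2[C@@](C)(CCC=C(C)C)[C@@H](O)CC[C@@]2(C)[C@@H]1C=O | intermediate
22 | p-toluenesulfonylhydrazide | Cc1ccc(cc1)S(=O)(=O)NN | starting material
23 | N-tosylhydrazone | C=C1CC[C@@H]2[C@@](C)(CCC=C(C)C)[C@@H](O)CC[C@@]2(C)[C@@H]1/C=N/NS(=O)(=O)c1ccc(C)cc1 | intermediate
24 | methyl 3,5-dibromo-4-hydroxybenzoate | COC(=O)c1cc(Br)c(O)c(Br)c1 | starting material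
25 | TBSCl | C[Si](C)(Cl)C(C)(C)C | starting material
26 | methyl 3,5-dibromo-4-(TBSO)benzoate | COC(=O)c1cc(Br)c(O[Si](C)(C)C(C)(C)C)c(Br)c1 | intermediate
27 | trimethyl borate | COB(OC)OC | starting material
28 | methyl 3-bromo-4-(TBSO)-5-boronobenzoate | COC(=O)c1cc(Br)c(O[Si](C)(C)C(C)(C)C)c(B(O)O)c1 | intermediate
29 | benzyl-coupled alcohol | C=C1CC[C@@H]2[C@@](C)(CCC=C(C)C)[C@@H](O)CC[C@@]2(C)[C@@H]1Cc1cc(C(=O)OC)cc(Br)c1O[Si](C)(C)C(C)(C)C | intermediate
30 | carbon tetrabromide | BrC(Br)(Br)Br | starting material
31 | C8-bromide, protected acid/phenol | C=C1CC[C@@H]2[C@@](C)(CCC=C(C)C)[C@H](Br)CC[C@@]2(C)[C@@H]1Cc1cc(C(=O)OC)cc(Br)c1O[Si](C)(C)C(C)(C)C | intermediate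
32 | callophycoic acid H | C=C1CC[C@@H]2[C@@](C)(CCC=C(C)C)[C@H](Br)CC[C@@]2(C)[C@@H]1Cc1cc(C(=O)O)cc(Br)c1O | target

## Totals
Total steps: 20, including the 2-step arylboronic acid preparation in steps 16–17. Longest linear sequence: 18 steps from (S)-carvone.

Three steps most likely to fail:
1. **Step 5 (C9 configuration in the Johnson–Claisen).** The 1,2-induction from C10 may give the wrong C9 epimer.
   Fallback: ozonolyse the isopropenyl group of 7 to the methyl ketone, close ring B by intramolecular aldol condensation to a 3-methylcyclohexenone, and add homoprenylmagnesium bromide/CuI/TMSCl at C9. The axial C5-Me shields the β-face, so the chain should enter α.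
2. **Step 14 (kinetic deconjugation).** It may deprotonate the ring C2 CH2 instead of the methyl, or re-conjugate on workup.
   Fallback: reduce the tosylhydrazone of 17 with catecholborane/NaOAc (Kabalka transposition) to the C3(Me)=C4H alkene. Then carry out a Me2AlCl-promoted carbonyl-ene reaction with paraformaldehyde to install C4–CH2OH and the exocyclic methylene together. Oxidize to the aldehyde and epimerize it to the equatorial isomer before the same Barluenga coupling.
3. **Step 19 (SN2 at the neopentyl axial C8–OH).** It may be too slow or give elimination.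
   Fallback: drop the alcohol inversion and install C8–Br with its equatorial β-configuration directly. Use a bromonium-initiated (Br+, anti-addition) cation–olefin cyclization of a ring-A precursor carrying a C5-tethered trisubstituted alkene, as in the presumed biogenesis.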